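Which recipe leaves you more target after 8.0 h, ochre or blue, counted on the starting material you charged?

common to all: gas 37 mM (held)
- Monday's: starting material 0.12 M; second substrate 0.11 M; run made earlier
- ochre: starting material 0.11 M; second substrate 0.110 M; time 8.0 h
- blue: starting material 0.20 M; second substrate 0.300 M; time 8.0 h

- Monday's (time / min: target / %, starting material / %): 8.00: 4.3, 86.1; 12.0: 7.0, 79.1; 20.0: 14.1, 65.9; 25.0: 17.8, 61.1; 40.0: 27.9, 41.2; 60.0: 39.7, 27.0; 90.0: 48.2, 13.8

(readings scatter by 1 percentage point)

1. the winner by amount of target, in percent of the starting material charged; "neither" if no more than 2 percentage points parts them (ochre / blue / neither)
2. how much target is there at the end, in percent of the starting material charged: ochre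
3. how much target is there at the end, in percent of the starting material charged: blue

- at the start none of the gas is in solution

Take the time first. Between 25.0 min and 90.0 min, Monday's starting material halves about every 30.3 min. If ochre and blue keep near that pace, 8.0 h spans about 15.8 such periods, so lengthening the run should change little, and you are reckoning a share, the selectivity.

Now take the second substrate, and freeze what is nearly constant. The gas is held at a saturation of 37 mM, but none of it is in solution at the start, so taking the dissolved gas as one steady level, the same in ochre and blue, is a simplification of mine. My own assumption is that the unseen part of Monday's balance is starting material taken one to one by second substrate. Over that same stretch target gained 30 percentage points and the unseen part 17 points, a ratio of 1.80, while second substrate stood near 0.0745 M. Their product, 0.134 M, is the even level: the second substrate concentration at which target and the unseen part grow equally fast. The target share is then the even level divided by the even level plus the second substrate present. At the charged levels that gives 54.9% for ochre and 30.9% for blue.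

Last take the starting material: on my assumption, second substrate falls as the unseen part grows, and that fall scales with the starting material charged. Using the mean level over each run, I expect 61.1% in ochre and 36.7% in blue, so ochre should win.

The forecast differs from this on blue and on the winner, giving 56% for ochre, 68% for blue and blue as the winner, while warning that “the data barely show any dependence on the second substrate”.

The winner in the flasks is ochre, with 57.5% in ochre and 30.1% in blue.

    starting material + partner → target (k = 30.0 L mol⁻¹ h⁻¹)
    starting material + second substrate → cross product (k = 6.90 L mol⁻¹ h⁻¹)
    partner → decomposed reagent (k = 0.0260 h⁻¹)
    gas ⇌ partner, rate k4*(csat - [partner]) (kL = 6.70 h⁻¹)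
    second substrate + partner → second product (k = 1.10 L mol⁻¹ h⁻¹)

The unseen part is cross product. The even level gave ochre 61.1% against the 57.5% found, and it stands high for blue, 36.7% against 30.1%. Now carry it to a neighbour of ochre charged with 0.44 M of second substrate. The charged level gives a target share of 23.4%, and the mean level gives 25.2%. That neighbour ends with 19.0% as target and 81.0% as cross product.

The runs were generated by integration with made-up constants.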